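**Retrosynthetic overview**
1. Target 21 ⇐ air oxidation of the 1,2,4-trihydroxy-5-methoxyarene 20 ⇐ one hydrogenation of the tris(benzyl ether) alkene 19 (C=C saturation plus three O-debenzylations). Only the methyl ether is kept, so the OH/OMe positions are fixed by construction.
2. 19 ⇐ olefin cross-metathesis of homoallylic acetate 17 with dodec-1-ene 18 (builds the C13 tail).
3. Key C–C bond (side-chain C2–C3): Brown asymmetric allylboration of arylacetaldehyde 12 with the allyl unit of allylmagnesium bromide 13, giving (R)-16.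
4. 12 ⇐ allylarene 10 ⇐ aromatic Claisen rearrangement of allyl ether 8 ⇐ phenol 6 ⇐ (Dakin, Vilsmeier, benzylation) methoxyhydroquinone 1.
5. No ring is constructed: the carbocycle is bought as the benzene ring of 1 and becomes the quinone in the last step.

Assumption: the stereocentre is (R) as read from the SMILES (OAc > CH2–quinone > C13 chain > H), and the target is made as the drawn 2-hydroxy-1,4-benzoquinone tautomer.

**Route**

Step 1
Reactants: 1 2-methoxybenzene-1,4-diol (methoxyhydroquinone)
Product: 2 1,4-bis(benzyloxy)-2-methoxybenzene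
Conditions: BnBr (2.3 equiv), K2CO3, DMF, N2, 60 °C
Reagents that add atoms: benzyl bromide, BrCc1ccccc1
Why: Williamson ether synthesis (SN2) on both phenoxides; benzyl is chosen because all benzyl ethers later fall in the same hydrogenation that saturates the chain.

Step 2
Reactants: 2 1,4-bis(benzyloxy)-2-methoxybenzene
Product: 4 2,5-bis(benzyloxy)-4-methoxybenzaldehyde, via aryl iminium chloride 3 (not isolated)
Conditions: POCl3, DMF, 0 → 75 °C; then ice/H2O
Reagents that add atoms: N,N-dimethylformamide, CN(C)C=O (formyl carbon); water, O (carbonyl oxygen)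
Why: Vilsmeier–Haack formylation attacks the one ring position that is para to one alkoxy group (OMe) and ortho to another, as with 1,2,4-trimethoxybenzene.

Step 3
Reactants: 4 2,5-bis(benzyloxy)-4-methoxybenzaldehyde
Product: 6 2,5-bis(benzyloxy)-4-methoxyphenol, via aryl formate 5 (not isolated)
Conditions: mCPBA, CH2Cl2, 0 °C → rt; then K2CO3 (cat.), MeOH, rt
Reagents that add atoms: mCPBA (3-chloroperoxybenzoic acid), OOC(=O)c1cccc(Cl)c1
Why: Dakin-type Baeyer–Villiger oxidation, in which the electron-rich aryl group migrates to give the formate; mild methanolysis then frees the phenol and installs the fourth ring oxygen.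

Step 4
Reactants: 6 2,5-bis(benzyloxy)-4-methoxyphenol; 7 allyl bromide
Product: 8 1-(allyloxy)-2,5-bis(benzyloxy)-4-methoxybenzene
Conditions: K2CO3, acetone, reflux
Reagents that add atoms: none
Why: Williamson O-allylation (SN2) of the only free phenol.

Step 5
Reactants: 8 1-(allyloxy)-2,5-bis(benzyloxy)-4-methoxybenzene
Product: 9 2-allyl-3,6-bis(benzyloxy)-4-methoxyphenol
Conditions: N,N-diethylaniline, Ar, 190 °C
Reagents that add atoms: none
Why: Aromatic Claisen [3,3]-sigmatropic rearrangement; only one ortho position carries hydrogen and the para position is blocked, so the allyl group lands regiospecifically between the new OH and an OBn group.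

Step 6
Reactants: 9 2-allyl-3,6-bis(benzyloxy)-4-methoxyphenol
Product: 10 3-allyl-1,2,4-tris(benzyloxy)-5-methoxybenzene
Conditions: BnBr, K2CO3, DMF, N2, 60 °C
Reagents that add atoms: benzyl bromide, BrCc1ccccc1
Why: Williamson ether synthesis; the oxygen that becomes the quinone hydroxyl now carries the same hydrogenolysable group as the two future carbonyl oxygens.

Step 7
Reactants: 10 3-allyl-1,2,4-tris(benzyloxy)-5-methoxybenzene
Product: 12 2-[2,3,6-tris(benzyloxy)-5-methoxyphenyl]acetaldehyde, via racemic diol 11 (not isolated)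
Conditions: OsO4 (2 mol%), NaIO4 (4 equiv), 2,6-lutidine, dioxane/H2O 3:1, rt; used crude at once
Reagents that add atoms: osmium tetroxide OsO4, O=[Os](=O)(=O)=O (catalytic carrier of the oxygen); sodium periodate NaIO4, [Na+].[O-]I(=O)(=O)=O (terminal oxidant that resupplies it)
Why: Lemieux–Johnson oxidation (dihydroxylation, then glycol cleavage) under buffered neutral conditions leaves the electron-rich ring and the benzyl ethers untouched.

Step 8
Reactants: 12 2-[2,3,6-tris(benzyloxy)-5-methoxyphenyl]acetaldehyde; 13 allylmagnesium bromide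
Product: 16 (R)-1-[2,3,6-tris(benzyloxy)-5-methoxyphenyl]pent-4-en-2-ol, via B-allyldiisopinocampheylborane 14 (not isolated), via borinate ester 15 (not isolated)
Conditions: (+)-Ipc2BOMe (from (−)-α-pinene), 13, Et2O, −78 °C → rt; then 12, Et2O, −78 °C; then 3 M NaOH, 30% H2O2, 0 °C → rt
Reagents that add atoms: none
Why: Brown asymmetric allylboration (carbonyl allylation) through a closed chair six-membered transition state; the isopinocampheyl groups from (−)-α-pinene deliver allyl to the Re face of the aldehyde, which sets the carbinol centre as (R). The −78 °C addition of a non-basic reagent outruns enolisation of the arylacetaldehyde; ee is checked by Mosher ester analysis.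

Step 9
Reactants: 16 (R)-1-[2,3,6-tris(benzyloxy)-5-methoxyphenyl]pent-4-en-2-ol
Product: 17 (R)-1-[2,3,6-tris(benzyloxy)-5-methoxyphenyl]pent-4-en-2-yl acetate
Conditions: Ac2O, pyridine, DMAP (cat.), CH2Cl2, rt
Reagents that add atoms: acetic anhydride, CC(=O)OC(C)=O
Why: DMAP-catalysed O-acylation; the C–O bond at the stereocentre is not broken, so the configuration is retained.

Step 10
Reactants: 17 (R)-1-[2,3,6-tris(benzyloxy)-5-methoxyphenyl]pent-4-en-2-yl acetate; 18 dodec-1-ene
Product: 19 (R)-1-[2,3,6-tris(benzyloxy)-5-methoxyphenyl]pentadec-4-en-2-yl acetate (E/Z mixture)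
Conditions: 18 (4 equiv), second-generation Grubbs catalyst (H2IMes)(PCy3)Cl2Ru=CHPh (3 mol%), 1,4-benzoquinone (10 mol%), CH2Cl2, 40 °C
Reagents that add atoms: none
Why: Olefin cross-metathesis of two terminal alkenes, driven by loss of ethene; excess 18 suppresses homodimerisation of 17, benzoquinone suppresses double-bond migration, and the E/Z ratio is irrelevant because the alkene is hydrogenated next.

Step 11
Reactants: 19 (R)-1-[2,3,6-tris(benzyloxy)-5-methoxyphenyl]pentadec-4-en-2-yl acetate
Product: 21 3-[(2R)-2-acetoxypentadecyl]-2-hydroxy-5-methoxy-1,4-benzoquinone, via trihydroxybenzene 20 (not isolated)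
Conditions: H2 (1 atm), 10% Pd/C, EtOAc/EtOH 4:1, rt; filter; then air (O2), rt
Reagents that add atoms: none
Why: Catalytic hydrogenation saturates the alkene and hydrogenolyses the three aryl benzyl ethers; the resulting 1,2,4-trihydroxybenzene autoxidises to the 2-hydroxy-1,4-benzoquinone. The secondary acetate and the homobenzylic stereocentre are inert to both operations.

**Compound list**
1 | 2-methoxybenzene-1,4-diol (methoxyhydroquinone) | COc1cc(O)ccc1O | starting material
2 | 1,4-bis(benzyloxy)-2-methoxybenzene | COc1cc(OCc2ccccc2)ccc1OCc1ccccc1 | intermediate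
3 | N-{[2,5-bis(benzyloxy)-4-methoxyphenyl]methylidene}-N-methylmethanaminium chloride | C[N+](C)=Cc1cc(OCc2ccccc2)c(OC)cc1OCc1ccccc1.[Cl-] | intermediate (not isolated)
4 | 2,5-bis(benzyloxy)-4-methoxybenzaldehyde | O=Cc1cc(OCc2ccccc2)c(OC)cc1OCc1ccccc1 | intermediate
5 | 2,5-bis(benzyloxy)-4-methoxyphenyl formate | O=COc1cc(OCc2ccccc2)c(OC)cc1OCc1ccccc1 | intermediate (not isolated)
6 | 2,5-bis(benzyloxy)-4-methoxyphenol | Oc1cc(OCc2ccccc2)c(OC)cc1OCc1ccccc1 | intermediate
7 | allyl bromide (3-bromoprop-1-ene) | C=CCBr | starting material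
8 | 1-(allyloxy)-2,5-bis(benzyloxy)-4-methoxybenzene | C=CCOc1cc(OCc2ccccc2)c(OC)cc1OCc1ccccc1 | intermediate
9 | 2-allyl-3,6-bis(benzyloxy)-4-methoxyphenol | C=CCc1c(O)c(OCc2ccccc2)cc(OC)c1OCc1ccccc1 | intermediate
10 | 3-allyl-1,2,4-tris(benzyloxy)-5-methoxybenzene | C=CCc1c(OCc2ccccc2)c(OCc2ccccc2)cc(OC)c1OCc1ccccc1 | intermediate
11 | 3-[2,3,6-tris(benzyloxy)-5-methoxyphenyl]propane-1,2-diol (racemic) | OCC(O)Cc1c(OCc2ccccc2)c(OCc2ccccc2)cc(OC)c1OCc1ccccc1 | intermediate (not isolated)
12 | 2-[2,3,6-tris(benzyloxy)-5-methoxyphenyl]acetaldehyde | O=CCc1c(OCc2ccccc2)c(OCc2ccccc2)cc(OC)c1OCc1ccccc1 | intermediate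
13 | allylmagnesium bromide | C=CC[Mg]Br | starting material
14 | B-allyldiisopinocampheylborane, both isopinocampheyl groups from (−)-α-pinene (configured as in (+)-isopinocampheol) | C=CCB([C@H]1C[C@H]2C[C@@H]([C@@H]1C)C2(C)C)[C@H]1C[C@H]2C[C@@H]([C@@H]1C)C2(C)C | intermediate (not isolated)
15 | (R)-1-[2,3,6-tris(benzyloxy)-5-methoxyphenyl]pent-4-en-2-yl diisopinocampheylborinate | C=CC[C@@H](OB([C@H]1C[C@H]2C[C@@H]([C@@H]1C)C2(C)C)[C@H]1C[C@H]2C[C@@H]([C@@H]1C)C2(C)C)Cc1c(OCc2ccccc2)c(OCc2ccccc2)cc(OC)c1OCc1ccccc1 | intermediate (not isolated)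
16 | (R)-1-[2,3,6-tris(benzyloxy)-5-methoxyphenyl]pent-4-en-2-ol | C=CC[C@@H](O)Cc1c(OCc2ccccc2)c(OCc2ccccc2)cc(OC)c1OCc1ccccc1 | intermediate
17 | (R)-1-[2,3,6-tris(benzyloxy)-5-methoxyphenyl]pent-4-en-2-yl acetate | C=CC[C@@H](OC(C)=O)Cc1c(OCc2ccccc2)c(OCc2ccccc2)cc(OC)c1OCc1ccccc1 | intermediate
18 | dodec-1-ene | C=CCCCCCCCCCC | starting material
19 | (R)-1-[2,3,6-tris(benzyloxy)-5-methoxyphenyl]pentadec-4-en-2-yl acetate (E/Z mixture, E shown) | CCCCCCCCCC/C=C/C[C@@H](OC(C)=O)Cc1c(OCc2ccccc2)c(OCc2ccccc2)cc(OC)c1OCc1ccccc1 | intermediate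
20 | (R)-1-(2,3,6-trihydroxy-5-methoxyphenyl)pentadecan-2-yl acetate | CCCCCCCCCCCCC[C@H](Cc1c(O)c(O)cc(OC)c1O)OC(C)=O | intermediate (not isolated)
21 | 3-[(2R)-2-acetoxypentadecyl]-2-hydroxy-5-methoxy-1,4-benzoquinone | CCCCCCCCCCCCC[C@H](CC1=C(O)C(=O)C=C(OC)C1=O)OC(C)=O | target

**Totals**
Total step count: 11. Longest linear sequence: 11 steps (1 → 21).

**Steps most likely to fail, with fallbacks**

Step 5 (Claisen rearrangement). The risk is decomposition or oxidation of the very electron-rich ether and phenol at about 190 °C. The fallback sets out from phenol 6 and installs the allyl group by halogenation and cross-coupling instead of a sigmatropic shift. NBS (1.0 equiv, cat. i-Pr2NH, CH2Cl2, −78 → 0 °C) brominates ortho to the free OH to give 3,6-bis(benzyloxy)-2-bromo-4-methoxyphenol F1. BnBr/K2CO3 in DMF then gives 1,2,4-tris(benzyloxy)-3-bromo-5-methoxybenzene F2. Stille coupling of F2 with allyltributylstannane (Pd2(dba)3, P(t-Bu)3, CsF, dioxane, 100 °C) gives allylarene 10, where the route is rejoined.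

Step 8 (asymmetric allylboration). The risks are enolisation or self-condensation of the arylacetaldehyde and insufficient ee. The fallback sets out from aldehyde 12 and separates C–C bond formation from stereocontrol. Barbier allylation with Zn dust and allyl bromide 7 in THF/saturated aqueous NH4Cl at rt (tolerant of the enolisable aldehyde) gives racemic 1-[2,3,6-tris(benzyloxy)-5-methoxyphenyl]pent-4-en-2-ol F3. Lipase-catalysed kinetic resolution (Burkholderia cepacia lipase, vinyl acetate, MTBE, 40 °C, stopped near 50% conversion) acetylates the (R)-enantiomer, as expected from Kazlauskas' rule with CH2Ar as the large group, and so gives acetate 17 directly. It leaves (S)-1-[2,3,6-tris(benzyloxy)-5-methoxyphenyl]pent-4-en-2-ol F4, which Mitsunobu inversion (AcOH, PPh3, DIAD, THF, 0 °C) also converts into 17. The route is rejoined at 17.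

Step 10 (cross-metathesis). The risks are incomplete conversion, homodimer of 17, and chain-length homologues from double-bond migration that would be hard to separate. The fallback sets out from acetate 17 and builds the saturated chain by hydroboration and alkyl–alkyl Suzuki coupling. 9-BBN-H (THF, 0 °C → rt) gives the adduct (R)-5-(9-borabicyclo[3.3.1]nonan-9-yl)-1-[2,3,6-tris(benzyloxy)-5-methoxyphenyl]pentan-2-yl acetate F5, used in solution. Coupling with 1-bromodecane (Pd(OAc)2, PCy3, K3PO4·H2O, THF, rt) gives (R)-1-[2,3,6-tris(benzyloxy)-5-methoxyphenyl]pentadecan-2-yl acetate F6. Hydrogenolysis of F6 under the conditions of step 11 gives triol 20, where the route is rejoined, and air oxidation gives 21.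

**Further compounds**
F1 | step 5 | 3,6-bis(benzyloxy)-2-bromo-4-methoxyphenol | Oc1c(Br)c(OCc2ccccc2)c(OC)cc1OCc1ccccc1
F2 | step 5 | 1,2,4-tris(benzyloxy)-3-bromo-5-methoxybenzene | Brc1c(OCc2ccccc2)c(OCc2ccccc2)cc(OC)c1OCc1ccccc1
F3 | step 8 | racemic 1-[2,3,6-tris(benzyloxy)-5-methoxyphenyl]pent-4-en-2-ol | C=CCC(O)Cc1c(OCc2ccccc2)c(OCc2ccccc2)cc(OC)c1OCc1ccccc1
F4 | step 8 | (S)-1-[2,3,6-tris(benzyloxy)-5-methoxyphenyl]pent-4-en-2-ol | C=CC[C@H](O)Cc1c(OCc2ccccc2)c(OCc2ccccc2)cc(OC)c1OCc1ccccc1
F5 | step 10 | (R)-5-(9-borabicyclo[3.3.1]nonan-9-yl)-1-[2,3,6-tris(benzyloxy)-5-methoxyphenyl]pentan-2-yl acetate | C1CC2CCCC(C1)B2CCC[C@H](Cc1c(OCc2ccccc2)c(OCc2ccccc2)cc(OC)c1OCc1ccccc1)OC(C)=O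
F6 | step 10 | (R)-1-[2,3,6-tris(benzyloxy)-5-methoxyphenyl]pentadecan-2-yl acetate | CCCCCCCCCCCCC[C@H](Cc1c(OCc2ccccc2)c(OCc2ccccc2)cc(OC)c1OCc1ccccc1)OC(C)=O
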